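**Retrosynthetic overview**
- Last bond: C4–OMe, made by an oxidative vinylogous C–O coupling of the 4-unsubstituted enone with methanol (new copper method); this sets C4.
- Before that: the aryl carbinol comes from a Felkin–Anh addition of the arylmagnesium bromide to an α-methyl aldehyde, and the ring C=O from a singlet-oxygen ene/Kornblum–DeLaMare oxygenation of a cyclohexene (C–O bond formation with allylic shift).
- The quaternary carbon and its methyl-bearing neighbour come from an iridium-catalysed isomerisation–Claisen rearrangement of an (S)-cyclohexenyl allyl ether, so every carbon stereocentre is relayed from one C–O stereocentre.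
- That ether comes from 3-ethoxycyclohex-2-en-1-one by Stork–Danheiser allylation, CBS reduction and O-allylation.
- Rings: the single carbocycle is bought; no ring-forming step is needed.

Assumption: the SMILES is read as (4S,6S) in the ring and (1S,2R) in the side chain (methyl and hydroxyl syn; methoxy cis to the side chain), and 3,4-dimethoxyphenylmagnesium bromide is bought as its THF solution.

**Step 1**
Reactants: 1 3-ethoxycyclohex-2-en-1-one; 2 allylmagnesium bromide
Product: 4 3-allylcyclohex-2-en-1-one, via tertiary carbinol adduct 3 (not isolated)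
Conditions: 2 (1.2 equiv), THF/Et2O, 0 °C; then 1 M aq HCl, 0 °C, 20 min
Reagents that add atoms: allylmagnesium bromide 2 (C=CC[Mg]Br); water (O)
Why: Stork–Danheiser sequence: 1,2-addition of the Grignard reagent to the vinylogous ester, then acid hydrolysis of the enol ether with loss of ethanol and water transposes the carbonyl; brief cold acid keeps the allyl double bond out of conjugation; no stereocentre.

**Step 2**
Reactants: 4 3-allylcyclohex-2-en-1-one
Product: 5 (1S)-3-allylcyclohex-2-en-1-ol
Conditions: (R)-1-methyl-3,3-diphenyltetrahydro-1H,3H-pyrrolo[1,2-c][1,3,2]oxazaborole (10 mol %), catecholborane (1.5 equiv), toluene, −78 °C; aq NaOH work-up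
Reagents that add atoms: none
Why: Corey–Bakshi–Shibata reduction: the alkenyl arm acts as the large group, so the (R)-oxazaborolidine delivers hydride to give the (S)-carbinol; catecholborane at −78 °C reduces the C=O only and leaves the terminal alkene alone.

**Step 3**
Reactants: 5 (1S)-3-allylcyclohex-2-en-1-ol; 6 allyl bromide
Product: 7 (3S)-1-allyl-3-(allyloxy)cyclohex-1-ene
Conditions: NaH (1.3 equiv), 6 (1.5 equiv), Bu4NI (5 mol %), THF, 0 °C to rt
Reagents that add atoms: allyl bromide 6 (C=CCBr)
Why: Williamson etherification at oxygen; the C–O stereocentre is not touched.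

**Step 4**
Reactants: 7 (3S)-1-allyl-3-(allyloxy)cyclohex-1-ene
Product: 9 (2R)-2-[(1S)-1-allylcyclohex-2-en-1-yl]propanal, via (E)-propenyl ether 8 (not isolated)
Conditions: [IrCl(C8H14)2]2 (1 mol %), PCy3 (6 mol %), NaBPh4 (2 mol %), CH2Cl2/acetone 50:1, rt, 1 h; then PPh3 (6 mol %), toluene, 100 °C
Reagents that add atoms: none
Why: Olefin isomerisation–Claisen rearrangement: the cationic tris(phosphine) monovalent iridium catalyst isomerises the unhindered O-allyl group to the (E)-propenyl ether 8, and the thermal [3,3] shift runs suprafacially through a chair (methyl and exocyclic allyl equatorial; the vinyl carbon carries only H, so nothing forces a boat), which places the new C–C bond on the face the C–O bond leaves and sets the 1S quaternary carbon together with the 2R methyl-bearing carbon.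

**Step 5**
Reactants: 9 (2R)-2-[(1S)-1-allylcyclohex-2-en-1-yl]propanal
Product: 12 (2R)-2-[(1R)-1-allyl-2-oxocyclohex-3-en-1-yl]propanal, via allylic hydroperoxide 10 (not isolated), via peroxyacetate 11 (not isolated)
Conditions: O2, 5,10,15,20-tetraphenylporphyrin (0.5 mol %), white LED, CH2Cl2, 0 °C; then Ac2O (1.5 equiv), pyridine (3 equiv), 4-(dimethylamino)pyridine (5 mol %), 0 °C to rt
Reagents that add atoms: dioxygen (O=O)
Why: Schenck ene reaction: singlet oxygen can take an allylic hydrogen only from ring C4 (the other allylic carbon is quaternary), so oxygen goes to C2 next to the quaternary carbon with shift of the double bond, and Kornblum–DeLaMare-type elimination of the peroxyacetate gives the enone; the monosubstituted allyl alkene is much slower and no stereocentre is created (the 1R label is only a priority change).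

**Step 6**
Reactants: 12 (2R)-2-[(1R)-1-allyl-2-oxocyclohex-3-en-1-yl]propanal; 13 3,4-dimethoxyphenylmagnesium bromide
Product: 14 (6R)-6-allyl-6-[(1S,2R)-1-(3,4-dimethoxyphenyl)-1-hydroxypropan-2-yl]cyclohex-2-en-1-one
Conditions: 13 (1.15 equiv, 0.5 M in THF), THF, −78 °C, 1 h; sat. aq NH4Cl
Reagents that add atoms: 3,4-dimethoxyphenylmagnesium bromide 13 (COc1ccc([Mg]Br)cc1OC)
Why: Felkin–Anh-controlled Grignard addition: with the quaternary carbon as the large group anti to the incoming aryl and the α-hydrogen on the attack path, the (1S) carbinol syn to the methyl group forms; the aldehyde reacts far faster than the conjugated neopentyl ring ketone at −78 °C.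

**Step 7**
Reactants: 14 (6R)-6-allyl-6-[(1S,2R)-1-(3,4-dimethoxyphenyl)-1-hydroxypropan-2-yl]cyclohex-2-en-1-one
Product: 15 (4S,6S)-6-allyl-6-[(1S,2R)-1-(3,4-dimethoxyphenyl)-1-hydroxypropan-2-yl]-4-methoxycyclohex-2-en-1-one
Conditions: Cu(OTf)2 (10 mol %), 2,2′-(propane-2,2-diyl)bis[(4S)-4-tert-butyl-4,5-dihydro-1,3-oxazole] (12 mol %), 1,1,3,3-tetramethylguanidine (20 mol %), Ag2CO3 (1.1 equiv), MeOH/THF 1:1, 3 Å MS, 0 °C to rt, argon, dark
Reagents that add atoms: methanol (CO)
Why: Proposed new method: oxidative vinylogous C–H methoxylation; C4 is the only enolisable position (C6 is quaternary), so the guanidine and divalent copper give the copper dienolate; one-electron oxidation gives the γ-centred dienoxyl radical, which is captured by the bisoxazoline-ligated divalent copper methoxide to a trivalent copper allyl methoxide; C–O reductive elimination at C4 restores the conjugated enone while Ag2CO3 returns monovalent copper to the divalent state; the ligand, helped by a hydrogen bond from the side-chain hydroxyl to the copper-bound methoxide, is expected to deliver OMe to the face syn to the side chain (4S), but the intrinsic facial bias of the ring is uncertain and the ligand antipode may need to be swapped; methanol as cosolvent outcompetes intramolecular etherification; closest known reaction types are the copper-catalysed aerobic vinylogous γ-hydroxylation of enones, the Kharasch–Sosnovsky allylic oxidation and copper radical-relay C–H etherification.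

**Compound list**
1 | 3-ethoxycyclohex-2-en-1-one | CCOC1=CC(=O)CCC1 | starting material
2 | allylmagnesium bromide | C=CC[Mg]Br | starting material
3 | 1-allyl-3-ethoxycyclohex-2-en-1-ol (racemic tertiary carbinol, present as its bromomagnesium alkoxide until the acid quench) | CCOC1=CC(O)(CC=C)CCC1 | intermediate
4 | 3-allylcyclohex-2-en-1-one | C=CCC1=CC(=O)CCC1 | intermediate
5 | (1S)-3-allylcyclohex-2-en-1-ol | O[C@@H]1C=C(CC=C)CCC1 | intermediate
6 | allyl bromide | C=CCBr | starting material
7 | (3S)-1-allyl-3-(allyloxy)cyclohex-1-ene | C=CCO[C@@H]1C=C(CC=C)CCC1 | intermediate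
8 | (3S)-1-allyl-3-[(E)-prop-1-en-1-yloxy]cyclohex-1-ene | C/C=C/O[C@@H]1C=C(CC=C)CCC1 | intermediate
9 | (2R)-2-[(1S)-1-allylcyclohex-2-en-1-yl]propanal | C=CC[C@@]1([C@@H](C)C=O)CCCC=C1 | intermediate
10 | (2R)-2-[1-allyl-2-hydroperoxycyclohex-3-en-1-yl]propanal (quaternary carbon as in 9, both C–OOH epimers) | C=CC[C@@]1([C@@H](C)C=O)CCC=CC1OO | intermediate
11 | peroxyacetate of 10 | C=CC[C@@]1([C@@H](C)C=O)CCC=CC1OOC(C)=O | intermediate
12 | (2R)-2-[(1R)-1-allyl-2-oxocyclohex-3-en-1-yl]propanal | C=CC[C@@]1([C@@H](C)C=O)CCC=CC1=O | intermediate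
13 | 3,4-dimethoxyphenylmagnesium bromide | COc1ccc([Mg]Br)cc1OC | starting material
14 | (6R)-6-allyl-6-[(1S,2R)-1-(3,4-dimethoxyphenyl)-1-hydroxypropan-2-yl]cyclohex-2-en-1-one | C=CC[C@@]1([C@@H](C)[C@H](O)c2ccc(OC)c(OC)c2)CCC=CC1=O | intermediate
15 | (4S,6S)-6-allyl-6-[(1S,2R)-1-(3,4-dimethoxyphenyl)-1-hydroxypropan-2-yl]-4-methoxycyclohex-2-en-1-one | C=CC[C@@]1([C@@H](C)[C@H](O)c2ccc(OC)c(OC)c2)C[C@H](OC)C=CC1=O | target

**Step count**
Total steps: 7. Longest linear sequence: 7 (1 to 15).

**Three steps most likely to fail**

Step 7 (the new methoxylation). The dienoxyl radical may dimerise, the product may be oxidised again or epimerised at C4, the side-chain oxygen may close onto C4, or the wrong C4 epimer may dominate. The fallback uses known chemistry, sets out from 14 and comes back at 15. TBSOTf (2.5 equiv) and Et3N in CH2Cl2 silylate the carbinol and the dienolate together to give the bis-silyl compound, the benzylic TBS ether carrying a 2-silyloxy-1,3-diene F5. Vinylogous Rubottom oxidation with dimethyldioxirane at −78 °C, then AcOH/H2O, gives the (4S)-4-hydroxy enone TBS ether F6. Facial selectivity here rests on sterics only, so the C4 epimers may need separating. MeI/Ag2O gives the 4-methoxy enone TBS ether F7, and HF·pyridine in THF gives 15.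

Step 5 (singlet-oxygen ene). A cis-disubstituted cyclohexene is a slow ene partner and the allyl group or the aldehyde may compete. The fallback sets out from 9 and comes back at 12, replacing the ene reaction by epoxide opening. HC(OMe)3 and pyridinium p-toluenesulfonate in MeOH give the dimethyl acetal F1. mCPBA/NaHCO3 (1.0 equiv, 0 °C) epoxidises the more electron-rich ring alkene to the epoxide F2. LiNEt2 in Et2O removes the only available β-hydrogen (ring C4) to give the transposed allylic alcohol F3. Dess–Martin periodinane gives the enone acetal F4, and aqueous HCl in acetone frees 12.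

Step 4 (isomerisation–Claisen). The iridium hydride may also move the C-allyl double bond into conjugation, and a boat pathway would erode the 2R centre.

**Further compounds**
F1 | step 5 | dimethyl acetal of 9 | C=CC[C@@]1([C@@H](C)C(OC)OC)CCCC=C1
F2 | step 5 | ring epoxide of F1 (epoxide face mixture) | C=CC[C@@]1([C@@H](C)C(OC)OC)CCCC2OC12
F3 | step 5 | transposed allylic alcohol, dimethyl acetal | C=CC[C@@]1([C@@H](C)C(OC)OC)CCC=CC1O
F4 | step 5 | dimethyl acetal of 12 | C=CC[C@@]1([C@@H](C)C(OC)OC)CCC=CC1=O
F5 | step 7 | benzylic TBS ether and TBS dienol ether of 14 | C=CC[C@@]1([C@@H](C)[C@H](O[Si](C)(C)C(C)(C)C)c2ccc(OC)c(OC)c2)CC=CC=C1O[Si](C)(C)C(C)(C)C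
F6 | step 7 | (4S)-4-hydroxy enone, benzylic TBS ether | C=CC[C@@]1([C@@H](C)[C@H](O[Si](C)(C)C(C)(C)C)c2ccc(OC)c(OC)c2)C[C@H](O)C=CC1=O
F7 | step 7 | benzylic TBS ether of 15 | C=CC[C@@]1([C@@H](C)[C@H](O[Si](C)(C)C(C)(C)C)c2ccc(OC)c(OC)c2)C[C@H](OC)C=CC1=O
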